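**Plan**

- Numbering: the heptane chain runs from C1 (CH2 on the 4-hydroxy-3-methoxyphenyl ring) to C7 (CH2 on the 4-hydroxy-3,5-dimethoxyphenyl ring); O3 and O5 are the hydroxyl oxygens.
- Enabling feature: the anti C3–OH/C5–OH pair next to benzylic C1 is the ring-opened form of an all-cis 2-aryl-tetrahydropyran-4-ol (ring atoms O5, C1, C2, C3, C4, C5). Its benzylic C1–O5 bond sits para to a phenol and can be cut reductively.
- Retrosynthesis: re-join C1–O5 to the tetrahydropyran; cut O5–C1, C1–C2 and C3–O in one Prins disconnection to vanillin acetate and an (S)-homoallylic alcohol; cut C4–C5 (allylation); trace the C5–C7 arm to 4-allyl-2,6-dimethoxyphenol.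
- Forward: the syringyl arm is protected, hydroborated, oxidised and allylated; the Prins step joins the two halves and closes the single, temporary ring; ester removal and hydrogenolysis of C1–O5 open it to the chain.
- Stereochemistry: C5 (S) comes from a reagent-controlled Brown allylation; C3 (S) is relayed from C5 through the chair Prins transition state with equatorial trifluoroacetate capture; the auxiliary C1 centre is erased at the end.

Key step: step 5

Assumption: (+)-Ipc2B(allyl) denotes the allylborane derived from (−)-α-pinene, which is taken to deliver allyl to the Re face of unbranched aliphatic aldehydes.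

**Step 1**
Reactants: 1 4-allyl-2,6-dimethoxyphenol
Product: 2 4-allyl-2,6-dimethoxyphenyl pivalate
Conditions: PivCl, Et3N, DMAP (cat.), CH2Cl2, 0 °C to rt
Reagents that add atoms: pivaloyl chloride, CC(C)(C)C(Cl)=O
Why: DMAP-catalysed O-acylation of the phenol (nucleophilic acyl substitution) should proceed cleanly, and the pivalate is chosen because it should withstand the buffered peroxide work-ups of steps 2 and 4, resist trifluoroacetic acid and inductively temper the syringyl ring.

**Step 2**
Reactants: 2 4-allyl-2,6-dimethoxyphenyl pivalate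
Product: 4 4-(3-hydroxypropyl)-2,6-dimethoxyphenyl pivalate, via B-alkyl-9-borabicyclononane adduct 3 (not isolated)
Conditions: 9-BBN, THF, 0 °C to rt; then pH 7 buffer (NaH2PO4/Na2HPO4), 30% H2O2, 0 °C to rt
Reagents that add atoms: hydrogen peroxide, OO
Why: Hydroboration–oxidation, in which 9-BBN should add anti-Markovnikov to the terminal alkene without reducing the aryl ester and buffered peroxide converts the primary C–B bond into C–OH.

**Step 3**
Reactants: 4 4-(3-hydroxypropyl)-2,6-dimethoxyphenyl pivalate
Product: 5 2,6-dimethoxy-4-(3-oxopropyl)phenyl pivalate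
Conditions: TEMPO (cat.), PhI(OAc)2, CH2Cl2, rt
Reagents that add atoms: none
Why: The oxoammonium-mediated TEMPO/PhI(OAc)2 oxidation of a primary alcohol should stop at the aldehyde under neutral conditions that spare the pivalate and the acylated, electron-rich ring.

**Step 4**
Reactants: 5 2,6-dimethoxy-4-(3-oxopropyl)phenyl pivalate
Product: 7 4-[(3S)-3-hydroxyhex-5-en-1-yl]-2,6-dimethoxyphenyl pivalate, via diisopinocampheylborinate ester 6 (not isolated)
Conditions: (+)-Ipc2B(allyl), Et2O, −78 °C; then pH 7 buffer (NaH2PO4/Na2HPO4), MeOH, 30% H2O2, 0 °C to rt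
Reagents that add atoms: (+)-B-allyldiisopinocampheylborane, C=CCB([C@H]1C[C@H]2C[C@@H]([C@@H]1C)C2(C)C)[C@H]1C[C@H]2C[C@@H]([C@@H]1C)C2(C)C
Why: Brown allylation through a closed six-membered chair transition state, in which the isopinocampheyl groups of the (−)-α-pinene-derived reagent should direct allyl to the Re face of the aldehyde and so set the (3S) carbinol that becomes C5 of the target, after which buffered peroxide cleaves borinate 6 without touching the pivalate.

**Step 5**
Reactants: 7 4-[(3S)-3-hydroxyhex-5-en-1-yl]-2,6-dimethoxyphenyl pivalate; 8 vanillin acetate (4-formyl-2-methoxyphenyl acetate)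
Product: 10 (2S,4R,6S)-2-(4-acetoxy-3-methoxyphenyl)-6-[2-(3,5-dimethoxy-4-pivaloyloxyphenyl)ethyl]tetrahydro-2H-pyran-4-yl trifluoroacetate, via E-oxocarbenium trifluoroacetate 9 (not isolated)
Conditions: CF3CO2H/CH2Cl2 (1:4), 0 °C to rt; then aq NaHCO3; crude ester carried on
Reagents that add atoms: trifluoroacetic acid, OC(=O)C(F)(F)F
Why: Acid-promoted condensation of 7 with 8 should give a hemiacetal that ionises to the E-oxocarbenium ion 9, whose terminal alkene attacks C1 (Prins cyclisation; the closest known reaction type is the trifluoroacetic acid Prins synthesis of all-cis 2,6-disubstituted tetrahydropyran-4-ols from homoallylic alcohols and aryl aldehydes). The tetrahydropyran closes in a 6-endo-trig mode through a chair transition state, forming O5–C1 and C1–C2, and the resulting secondary cation at C3 is captured by trifluoroacetate to form C3–O. C1 (ring C2, S) is set by the chair in which the aryl group of the E-oxocarbenium ion and the arylethyl chain on C5 are both equatorial, so it is relayed from the existing C5 centre (ring C6, S). C3 (ring C4, R) is set by equatorial attack of trifluoroacetate on the tetrahydropyranyl cation of that same chair, again under control of C5, giving the all-cis ring that corresponds to the anti C3/C5 diol. The step needs preservation of the C5 configuration and alkene-over-arene chemoselectivity: the para-acetoxy group on the aldehyde ring disfavours benzylic ionisation and 2-oxonia-Cope scrambling, the pivalate lowers the nucleophilicity of the syringyl ring, and the six-membered chair closure should outpace the seven-membered Friedel–Crafts alternative.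

**Step 6**
Reactants: 10 (2S,4R,6S)-2-(4-acetoxy-3-methoxyphenyl)-6-[2-(3,5-dimethoxy-4-pivaloyloxyphenyl)ethyl]tetrahydro-2H-pyran-4-yl trifluoroacetate
Product: 11 (2S,4R,6S)-2-(4-hydroxy-3-methoxyphenyl)-6-[2-(4-hydroxy-3,5-dimethoxyphenyl)ethyl]tetrahydro-2H-pyran-4-ol
Conditions: NaOMe, MeOH, 50 °C (Ar); then aq NH4Cl
Reagents that add atoms: none
Why: Methoxide transesterification (methanolysis) should remove the trifluoroacetate, the aryl acetate and the hindered aryl pivalate while the ring ether and the three stereocentres are inert to base, and freeing the para-hydroxyl arms the C1–O5 bond for the cleavage that follows.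

**Step 7**
Reactants: 11 (2S,4R,6S)-2-(4-hydroxy-3-methoxyphenyl)-6-[2-(4-hydroxy-3,5-dimethoxyphenyl)ethyl]tetrahydro-2H-pyran-4-ol
Product: 12 (3S,5S)-1-(4-hydroxy-3-methoxyphenyl)-7-(4-hydroxy-3,5-dimethoxyphenyl)heptane-3,5-diol
Conditions: H2 (3 bar), Pd(OH)2/C, MeOH/AcOH (10:1), rt
Reagents that add atoms: none
Why: Catalytic hydrogenolysis of the C1–O5 bond, the only benzylic ether in 11 and activated by the para-hydroxyl, should turn C1 into CH2 and leave the ring oxygen on C5 as a hydroxyl, so the untouched C3 and C5 centres appear as the (3S,5S) anti diol.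

**Compound list**

1 | 4-allyl-2,6-dimethoxyphenol | C=CCc1cc(OC)c(O)c(OC)c1 | starting material
2 | 4-allyl-2,6-dimethoxyphenyl pivalate | C=CCc1cc(OC)c(OC(=O)C(C)(C)C)c(OC)c1 | intermediate
3 | 9-[3-(3,5-dimethoxy-4-pivaloyloxyphenyl)propyl]-9-borabicyclo[3.3.1]nonane (formed in the flask) | CC(C)(C)C(=O)Oc1c(OC)cc(CCCB2C3CCCC2CCC3)cc1OC | intermediate
4 | 4-(3-hydroxypropyl)-2,6-dimethoxyphenyl pivalate | CC(C)(C)C(=O)Oc1c(OC)cc(CCCO)cc1OC | intermediate
5 | 2,6-dimethoxy-4-(3-oxopropyl)phenyl pivalate | CC(C)(C)C(=O)Oc1c(OC)cc(CCC=O)cc1OC | intermediate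
6 | (3S)-1-(3,5-dimethoxy-4-pivaloyloxyphenyl)hex-5-en-3-yl diisopinocampheylborinate (formed in the flask) | C=CC[C@H](CCc1cc(OC)c(OC(=O)C(C)(C)C)c(OC)c1)OB([C@H]1C[C@H]2C[C@@H]([C@@H]1C)C2(C)C)[C@H]1C[C@H]2C[C@@H]([C@@H]1C)C2(C)C | intermediate
7 | 4-[(3S)-3-hydroxyhex-5-en-1-yl]-2,6-dimethoxyphenyl pivalate | C=CC[C@@H](O)CCc1cc(OC)c(OC(=O)C(C)(C)C)c(OC)c1 | intermediate
8 | vanillin acetate (4-formyl-2-methoxyphenyl acetate) | CC(=O)Oc1ccc(C=O)cc1OC | starting material
9 | E-oxocarbenium ion from 7 and 8, trifluoroacetate salt (formed in the flask) | CC(=O)Oc1ccc(/C=[O+]/[C@H](CC=C)CCc2cc(OC)c(OC(=O)C(C)(C)C)c(OC)c2)cc1OC.[O-]C(=O)C(F)(F)F | intermediate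
10 | (2S,4R,6S)-2-(4-acetoxy-3-methoxyphenyl)-6-[2-(3,5-dimethoxy-4-pivaloyloxyphenyl)ethyl]tetrahydro-2H-pyran-4-yl trifluoroacetate (all-cis) | CC(=O)Oc1ccc(cc1OC)[C@@H]2C[C@H](OC(=O)C(F)(F)F)C[C@H](CCc3cc(OC)c(OC(=O)C(C)(C)C)c(OC)c3)O2 | intermediate
11 | (2S,4R,6S)-2-(4-hydroxy-3-methoxyphenyl)-6-[2-(4-hydroxy-3,5-dimethoxyphenyl)ethyl]tetrahydro-2H-pyran-4-ol (all-cis) | Oc1ccc(cc1OC)[C@@H]2C[C@H](O)C[C@H](CCc3cc(OC)c(O)c(OC)c3)O2 | intermediate
12 | (3S,5S)-1-(4-hydroxy-3-methoxyphenyl)-7-(4-hydroxy-3,5-dimethoxyphenyl)heptane-3,5-diol | COc1cc(CC[C@H](O)C[C@@H](O)CCc2cc(OC)c(O)c(OC)c2)ccc1O | target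

**Step count and risks**

Total step count: 7. Longest linear sequence: 7 steps (1 to 12); vanillin acetate 8 enters at step 5.

Steps most likely to fail:

1. Step 5 (Prins cyclisation). The risks are side-chain exchange and erosion of the C5 configuration through 2-oxonia-Cope rearrangement of the oxocarbenium ion, and electrophilic attack of the cationic intermediates on the syringyl ring instead of the alkene. The fallback builds the same ring at the ketone oxidation level by aldol and oxa-Michael chemistry; it sets out from 7 and comes back at 11. Tsuji–Wacker oxidation of 7 (PdCl2, CuCl, O2, DMF/H2O) should give the β-hydroxy methyl ketone 4-[(3S)-3-hydroxy-5-oxohexyl]-2,6-dimethoxyphenyl pivalate F1. Its dibutylboron enolate, formed on the methyl side with Bu2BOTf and iPr2NEt at −78 °C, would add to 8 to give the aldol 4-[(3S)-7-(4-acetoxy-3-methoxyphenyl)-3,7-dihydroxy-5-oxoheptyl]-2,6-dimethoxyphenyl pivalate F2 as both C7 epimers. TsOH (cat.) in CH2Cl2 should dehydrate F2 and close the ring by reversible 6-endo oxa-Michael addition to the thermodynamically preferred 2,6-cis ketone (2S,6S)-2-(4-acetoxy-3-methoxyphenyl)-6-[2-(3,5-dimethoxy-4-pivaloyloxyphenyl)ethyl]tetrahydro-4H-pyran-4-one F3. NaBH4 in MeOH/THF at −40 °C (axial hydride delivery) would give the all-cis alcohol (2S,4R,6S)-2-(4-acetoxy-3-methoxyphenyl)-6-[2-(3,5-dimethoxy-4-pivaloyloxyphenyl)ethyl]tetrahydro-2H-pyran-4-ol F4. Methanolysis of F4 under the conditions of step 6 returns the route at 11.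

2. Step 7 (hydrogenolysis). The risks are stalling of the cleavage because the benzylic C–O bond is held in a ring and adsorbs poorly on the catalyst, or partial saturation of the electron-rich rings if the pressure is raised. The fallback replaces surface hydrogenolysis by ionic hydrogenation, a different bond-breaking mechanism and not a change of catalyst; it sets out from 11 and comes back at 12. Treatment with excess Et3SiH and CF3CO2H in CH2Cl2 at 0 °C should protonate the ring oxygen and ionise C1–O5 with help from the para-hydroxyl to the para-quinone methide/benzylic cation, which the silane reduces. A short K2CO3/MeOH treatment would remove any trifluoroacetate or silyl groups taken up by the hydroxyls. No new compound arises (F0).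

3. Step 4 (allylation). The risks are incomplete facial selectivity with an unbranched aldehyde, and slow oxidative release of the product from the borinate under the buffered conditions needed to keep the aryl ester. The fallback is a catalytic Keck allylation, which sets out from 5 and comes back at 7. Allyltributylstannane with the Lewis acid formed from (R)-BINOL and Ti(OiPr)4 (4 Å molecular sieves, CH2Cl2, −20 °C) is expected to deliver allyl to the same Re face and needs no oxidative work-up. No new compound arises (F0).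

**Further compounds**

F1 | step 5 | 4-[(3S)-3-hydroxy-5-oxohexyl]-2,6-dimethoxyphenyl pivalate | CC(=O)C[C@@H](O)CCc1cc(OC)c(OC(=O)C(C)(C)C)c(OC)c1
F2 | step 5 | 4-[(3S)-7-(4-acetoxy-3-methoxyphenyl)-3,7-dihydroxy-5-oxoheptyl]-2,6-dimethoxyphenyl pivalate (both C7 epimers) | CC(=O)Oc1ccc(cc1OC)C(O)CC(=O)C[C@@H](O)CCc1cc(OC)c(OC(=O)C(C)(C)C)c(OC)c1
F3 | step 5 | (2S,6S)-2-(4-acetoxy-3-methoxyphenyl)-6-[2-(3,5-dimethoxy-4-pivaloyloxyphenyl)ethyl]tetrahydro-4H-pyran-4-one | CC(=O)Oc1ccc(cc1OC)[C@@H]2CC(=O)C[C@H](CCc3cc(OC)c(OC(=O)C(C)(C)C)c(OC)c3)O2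
F4 | step 5 | (2S,4R,6S)-2-(4-acetoxy-3-methoxyphenyl)-6-[2-(3,5-dimethoxy-4-pivaloyloxyphenyl)ethyl]tetrahydro-2H-pyran-4-ol | CC(=O)Oc1ccc(cc1OC)[C@@H]2C[C@H](O)C[C@H](CCc3cc(OC)c(OC(=O)C(C)(C)C)c(OC)c3)O2
F0 | step 7 | none | none
F0 | step 4 | none | none
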